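## The problem

The target is the isovanillate of a himachalane-type diol: a cyclohexene (ring A) cis-fused to a cycloheptane (ring B), with the ester on the allylic carbon of ring A and a tertiary methyl carbinol in ring B. Numbering used throughout: C1 and C6 are the ring-fusion methines (C1 beside the CMe2 carbon C11, C6 beside the methyl carbinol C7), C2=C3 is the ring A alkene with a methyl on C3, C4 bears the ester oxygen, C5 is the ring A methylene, and C8, C9 and C10 are the ring B methylenes running from C7 to C11. Four stereocentres have to be set, C1 (S), C4 (R), C6 (R) and C7 (S): H1 and H6 are cis, the C4 oxygen lies on their face of ring A, and the C7 hydroxyl lies on the concave face of ring B (trans to H6), so its methyl is on the convex face. C6 is the natural anchor: it can fix C1 if the C1 substituent is delivered intramolecularly across ring A, and the resulting cis-fused bicycle then offers a convex face that can steer reagents at C7 and C4; C4 and C7 cannot be expected to control each other. C1 is the hardest centre, a methine between the quaternary C11 and the C6 branch point, and the seven-membered ring has to be closed next to that congestion. The fragile elements are the allylic C4 ester (ionisation, SN2' attack, cleavage by hydrides and organometallics), the tertiary C7 alcohol (acid-promoted dehydration) and the guaiacol-type free phenol (oxidants, strong base), which together argue for esterification as the last step. The key step is possible because C6, C7, the C7 methyl and C8 form an isopropenyl group on a ring whose C4 oxygen, C3 methyl and C2=C3 alkene are the enone of carvone (1); C8 is then separated from C1 only by C9, C10 and C11, so a C9 aldehyde on a C1 side chain and the isopropenyl group form an enophile–ene pair whose union is ring B.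

## Retrosynthesis

**25 to 23 and 24.** The C4–O ester bond is cut first, with inversion at C4 in mind. Hydride reduction of a C4 ketone in this series is expected to give the alcohol cis to the ring B bond at C6 (the carvone to cis-carveol sense), which is the wrong epimer for direct acylation. An inverting Mitsunobu esterification of diol 23 with isovanillic acid (24) therefore does coupling and stereochemical correction in one step. Placing it last keeps the free phenol and the ester away from periodate, hydrides and organometallics. The forward reaction must be an SN2 displacement at the allylic carbon without SN2' or elimination, and must leave the tertiary C7 alcohol alone.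

**23 to 22.** The C7–CH3 bond is cut, giving hydroxy ketone 22. The neighbouring options (hydration, or epoxidation and hydride opening of a C7 methylene) would put oxygen on the accessible convex face, which is the wrong C7 epimer. A methyl nucleophile entering the ketone from the convex face leaves the oxygen on the concave face, as the target requires. The reagent must be weakly basic, because C6 is an epimerisable α-centre.

**22 to 19.** The C7 ketone is traced to the exocyclic methylene of enone 19 through glycol 20 and triol 21. The order is dictated by chemoselectivity. The methylene must be oxidised while C2=C3 is still an enone alkene (19 to 20). The C4 carbonyl must be reduced before any methyl nucleophile is present (20 to 21). The glycol serves as a masked ketone during that reduction and is cleaved afterwards (21 to 22). No protecting group is spent.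

**19 to 17.** The C9–H bond is exchanged for C9–OH via thionocarbonate 18. The hydroxyl is the unavoidable trace of a carbonyl enophile; a neutral radical deoxygenation removes it without touching the enone.

**17 to 16 (key disconnection).** The C8–C9 bond is cut and ring B opens to enone aldehyde 16. The alternative ring B bonds all lie next to a quaternary or fully substituted carbon (C10–C11, C6–C7, C1–C11); C8–C9 joins two unhindered carbons. The cut also turns C7, its methyl and C8 back into the isopropenyl group of carvone, so 16 is a monocyclic carvone derivative lacking only the C1 side chain. The forward reaction must choose the isopropenyl alkene over C2=C3, which is why C4 is a ketone in 16.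

**16 to 12.** The aldehyde is unmasked from methyl enol ether 15, whose C4 ketone comes from alcohol 14 and silyl ether 13. Enol ether 13 is the Wittig homologue of neopentyl aldehyde 12 (C9–C10 cut). The aldehyde is released only after C2=C3 has become an enone alkene, so it never coexists with a nucleophilic ring alkene under acid.

**12 to 8.** Aldehyde 12 comes from alcohol 11, and the C1–C11 bond is then cut by a retro-Ireland–Claisen step to tertiary allylic isobutyrate 8. Alkylation or conjugate addition at C1 would have to create a quaternary–tertiary bond cis to the C6 substituent against the steric bias. The [3,3] shift delivers C11 suprafacially from the C3 oxygen, so the C3 carbinol configuration alone sets C1. Both α-substituents are methyl, so ketene acetal geometry is irrelevant.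

**8 to 1.** Ester 8 is the acylation product of alcohol 6 with isobutyryl chloride (7). Alcohol 6 arises from epoxide 4 by selenide opening and selenoxide elimination, which moves the alkene to C1=C2 and leaves the oxygen on C3. Epoxide 4 is the silyl ether of epoxy alcohol 3, formed by hydroxyl-directed epoxidation of cis-carveol 2, the Luche product of (S)-carvone (1). Chirality is thus relayed from C6 to C4, to C3 and finally to C1.

## Roads not taken

**Alternative 1:** Ring A is disconnected at C1–C6, back to the vinyl δ-lactone A1, in which the C7 carboxyl is tied through oxygen to C3. In the forward sense the silyl ketene acetal of A1 undergoes a boat-type Ireland–Claisen ring contraction, C6 bonding to C1 as C3–O breaks, to give the ring A acid A2 with the C2=C3 alkene and the C1, C4 and C6 centres in place.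
- Merits: one step builds ring A and both fusion centres; the C4 oxygen is carried in its final configuration, so there is no late inversion, no C4 redox detour and no C9 oxygen to remove.
- Weak points: A1 has two stereocentres of its own (C4 and the quaternary C3 carbinol) and an E-alkene beside a quaternary carbon, all to be made by asymmetric synthesis. The new bond forms at C1 next to C11 through a strained boat. After A2, ring B is still open: the seven-membered ring must be closed at C7–C8 and C7 must still receive its methyl group with control.
- Comparison: A2 is better on C4 configuration and redox economy. The chosen plan sets against this a purchased stereocentre, and a key step that closes ring B and creates the C7 handle at once.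

**Alternative 2:** Ring B is disconnected at C10–C11 and C6–C7, back to the terpene-derived cyclopropyl enone A3 and 2-methylfuran A4. TiCl4 would open the cyclopropane bond between C6 and C11 to a C11 cation and a C6 titanium enolate, which add in turn to the two α-carbons of A4 in a formal (4+3) process, giving the oxygen-bridged tricyclic enone A5.
- Merits: the most convergent plan; all fifteen skeletal carbons are assembled in one step, C1 and the gem-dimethyl carbon are bought, and the C7 oxygen and methyl arrive together.
- Weak points: the cyclopropane has no donor substituent, so the step relies on a simple tertiary cation and must outrun Friedel–Crafts alkylation of A4 and elimination to an isopropenyl group. The regiochemistry of the unsymmetrical furan and the facial sense at C6 and C7 relative to C1 are not secured. A5 carries the ketone on C5 and the alkene at C3=C4, so the ring A functionality must be transposed. It also has an extra C8=C9 alkene and an ether bridge that must be cut at C10–O while keeping C7–O, although both are allylic.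
- Comparison: shorter to the skeleton than the chosen plan, but longer and less certain afterwards. The chosen plan places every functional group where the target needs it.

**Alternative 3:** Both rings are disconnected at C1–C6 and C4–C5, back to the acyclic trienone A6. An intramolecular Diels–Alder reaction of its vinyl ketone with the acetoxy diene would give the cis-fused keto acetate A7.
- Merits: on paper the shortest route. Both rings and C1, C4 and C6 form in one step from an achiral chain; C7 is already the ketone that the chosen route reaches only in step 17; no C9 oxygen is ever introduced.
- Weak points: there is no resident stereocentre, so absolute configuration depends on a chiral catalyst acting on a one-point-binding vinyl ketone. The tether closes a seven-membered ring, much slower than the usual five- or six-membered cases. The diene terminus is neopentyl-like, the cis or trans fusion (endo or exo) is not secured, and the vinyl ketone can polymerise.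
- Comparison: A7 has the same C4 configuration that the chosen route inverts, so it gains nothing there, but it is clearly ahead in step count and redox economy. The chosen plan sets against this a purchased absolute configuration, a cis fusion enforced by a suprafacial shift, and a ring B closure of a known type.

Key step: step 12

Remark on the chemistry: 17 and 18 are expected as C9 epimer mixtures that converge at 19 (the epimer with the hydroxyl on the H1/H6 face of ring B is drawn), and enol ethers 13 to 15 as E/Z mixtures that converge at 16 (E drawn).

## Route

Step 1
Reactants: 1 (S)-carvone
Product: 2 (1S,5S)-cis-carveol (C4 hydroxyl cis to the C6 isopropenyl group)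
Conditions: NaBH4, CeCl3·7H2O, MeOH, −78 °C
Reagents that add atoms: none
Why: Luche reduction gives clean 1,2-reduction of the enone; axial hydride delivery anti to the equatorial isopropenyl group should give the cis alcohol, as is known for carvone.

Step 2
Reactants: 2 (1S,5S)-cis-carveol
Product: 3 syn-epoxy alcohol (C2–C3 epoxide on the face of the C4 hydroxyl and the C6 isopropenyl group)
Conditions: VO(acac)2 (cat.), t-BuOOH, CH2Cl2, 0 °C to rt
Reagents that add atoms: tert-butyl hydroperoxide, CC(C)(C)OO
Why: Hydroxyl-directed epoxidation: the vanadium alkoxide–peroxide complex delivers oxygen to the allylic alkene on the face of the C4 hydroxyl, and the isopropenyl alkene, which has no directing group, should be left untouched.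

Step 3
Reactants: 3 syn-epoxy alcohol
Product: 4 TBS ether of 3
Conditions: TBSCl, imidazole, DMF, rt
Reagents that add atoms: tert-butyldimethylsilyl chloride, CC(C)(C)[Si](C)(C)Cl
Why: Standard silylation of a secondary alcohol; the ether blocks the C4 oxygen through the base, hydride and ylide steps and keeps acylation in step 5 on the tertiary oxygen.

Step 4
Reactants: 4 TBS ether of 3
Product: 6 tertiary allylic alcohol (C1=C2 alkene; C3 hydroxyl cis to the C4 silyloxy and C6 isopropenyl groups), via hydroxy selenide 5 (not isolated)
Conditions: PhSeSePh, NaBH4, EtOH, reflux; then H2O2 (30%), THF, 0 °C to rt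
Reagents that add atoms: none
Why: Selenide opening of the epoxide followed by selenoxide syn-elimination (Sharpless protocol). The selenolate attacks the secondary carbon C2 trans-diaxially in the half-chair that keeps the isopropenyl and silyloxy groups equatorial, so the oxygen stays on C3 with its configuration. The selenoxide can eliminate only towards C1 because C3 has no hydrogen.

Step 5
Reactants: 6 tertiary allylic alcohol, 7 isobutyryl chloride
Product: 8 tertiary allylic isobutyrate
Conditions: n-BuLi, THF, −78 °C; then 7, −78 to 0 °C
Reagents that add atoms: none
Why: O-acylation of a lithium tertiary alkoxide by an acid chloride, the usual answer to hindered tertiary alcohols; the low temperature limits silyl migration from the neighbouring oxygen.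

Step 6
Reactants: 8 tertiary allylic isobutyrate
Product: 11 neopentyl alcohol (C1 bears C(CH3)2CH2OH cis to the C6 isopropenyl group; C2=C3 alkene; C4 silyl ether), via silyl ketene acetal 9 (not isolated), via trimethylsilyl ester 10 (not isolated)
Conditions: LiN(iPr)2, TMSCl, Et3N, THF, −78 to 60 °C; then LiAlH4, 0 °C to rt
Reagents that add atoms: none
Why: Ireland–Claisen rearrangement followed by hydride reduction of the silyl ester in the same flask. The [3,3] shift is suprafacial across ring A, so C1–C11 forms on the face that carried the C3 ester oxygen, cis to the C6 isopropenyl group, and the alkene moves to C2=C3. Both α-substituents are methyl, so ketene acetal geometry does not matter and C11 is not stereogenic.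

Step 7
Reactants: 11 neopentyl alcohol
Product: 12 neopentyl aldehyde (C1 bears C(CH3)2CHO)
Conditions: Dess–Martin periodinane, NaHCO3, CH2Cl2, 0 °C to rt
Reagents that add atoms: none
Why: Dess–Martin oxidation of a hindered primary alcohol under buffered neutral conditions; the aldehyde has no α-hydrogen, so it cannot enolise or epimerise.

Step 8
Reactants: 12 neopentyl aldehyde
Product: 13 methyl enol ether (C1 bears C(CH3)2CH=CHOCH3)
Conditions: MeOCH2PPh3Cl, KN(SiMe3)2, THF, 0 °C to rt
Reagents that add atoms: (methoxymethyl)triphenylphosphonium chloride, COC[P+](c1ccccc1)(c1ccccc1)c1ccccc1.[Cl-]
Why: Wittig methoxymethylenation adds C9 as a masked aldehyde; the non-enolisable aldehyde tolerates the basic ylide.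

Step 9
Reactants: 13 methyl enol ether
Product: 14 allylic alcohol (free C4 hydroxyl; enol ether retained)
Conditions: Bu4NF, THF, rt
Reagents that add atoms: none
Why: Fluoride-mediated desilylation; the enol ether and both alkenes are inert to fluoride.

Step 10
Reactants: 14 allylic alcohol
Product: 15 enone enol ether (C4 ketone conjugated with C2=C3)
Conditions: MnO2, CH2Cl2, rt
Reagents that add atoms: none
Why: MnO2 oxidation is selective for allylic alcohols and is neutral, so the acid-sensitive enol ether survives.

Step 11
Reactants: 15 enone enol ether
Product: 16 enone aldehyde (C1 bears C(CH3)2CH2CHO cis to the C6 isopropenyl group)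
Conditions: 1 M HCl, THF, 0 °C to rt
Reagents that add atoms: water, O
Why: Acid-catalysed enol ether hydrolysis (C-protonation, hydration, loss of methanol) under mild conditions; the aldehyde appears only once C2=C3 is an enone alkene and no longer a nucleophile for Prins-type closure.

Step 12
Reactants: 16 enone aldehyde
Product: 17 bicyclic enone (cis-fused; C9 hydroxyl; exocyclic C7 methylene)
Conditions: Me2AlCl (2.5 equiv), CH2Cl2, −78 to 0 °C
Reagents that add atoms: none
Why: Type 2 intramolecular carbonyl-ene reaction: Me2AlCl binds the C9 aldehyde oxygen (a second equivalent sits on the enone oxygen), the C8 terminus of the isopropenyl group attacks C9 and a hydrogen of the C7 methyl passes to oxygen through a six-membered transition state, forming C8–C9 and leaving C7 as an exocyclic methylene. The closest known reaction type is the Me2AlCl-promoted cyclisation of ω-isopropenyl aldehydes to 3-methylenecycloalkanols, established for six- and seven-membered rings. Ring B closes in the type 2 mode (tether on the central ene carbon C7), 7-exo at the aldehyde carbon with C7 and C8 both inside the new ring. The one new stereocentre, C9, is set by the orientation of the aldehyde in the cyclic array; it is not relied on because step 14 removes it. C1 and C6 are untouched, and their cis relationship together with the gem-dimethyl group on C11 holds C8 and C9 within bonding distance. The selectivity needed is for the isopropenyl alkene over C2=C3: attack by C2 would place positive charge on C3 next to the C4 carbonyl, so the enone alkene is inert, whereas with an ether at C4 a five-membered type 1 closure onto C2 would compete. Hydrogen transfer from the methyl and not from C6–H is expected because C6–H lies in the tether and cannot reach the oxygen. Me2AlCl also consumes the proton released (as methane), which suppresses alkene migration and chloride capture.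

Step 13
Reactants: 17 bicyclic enone
Product: 18 C9 O-phenyl thionocarbonate
Conditions: PhOC(S)Cl, pyridine, DMAP (cat.), CH2Cl2, rt
Reagents that add atoms: O-phenyl chlorothionoformate, S=C(Cl)Oc1ccccc1
Why: Thioacylation of the secondary alcohol under weakly basic conditions; this avoids the alkoxide and CS2 of a xanthate preparation, which would enolise the enone towards C1.

Step 14
Reactants: 18 C9 O-phenyl thionocarbonate
Product: 19 deoxygenated enone (C9 methylene; exocyclic C7 methylene; C4 ketone)
Conditions: Bu3SnH, AIBN (cat.), toluene, 100 °C
Reagents that add atoms: none
Why: Barton–McCombie deoxygenation: the stannyl radical adds to C=S far faster than to the enone, and the C9 radical should be reduced before it can add across the ring to C2.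

Step 15
Reactants: 19 deoxygenated enone
Product: 20 enone glycol (C7 tertiary hydroxyl cis to H6; C7 hydroxymethyl)
Conditions: OsO4 (cat.), NMO, acetone–H2O, rt
Reagents that add atoms: N-methylmorpholine N-oxide, C[N+]1([O-])CCOCC1; water, O
Why: Upjohn dihydroxylation: electrophilic OsO4 selects the electron-rich 1,1-disubstituted alkene over the electron-poor, hindered enone alkene. The C7 configuration formed here (convex-face attack expected) is erased in step 17.

Step 16
Reactants: 20 enone glycol
Product: 21 triol (C4 hydroxyl cis to the C6–C7 bond)
Conditions: NaBH4, CeCl3·7H2O, MeOH, −78 °C
Reagents that add atoms: none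
Why: Luche 1,2-reduction: hydride enters from the ring A face opposite the ring B bonds, as in step 1, giving the C4 alcohol cis to C7. The glycol is inert, so C7 stays masked while the only carbonyl present is reduced.

Step 17
Reactants: 21 triol
Product: 22 hydroxy ketone (C7 ketone; C4 hydroxyl)
Conditions: NaIO4, THF–H2O, 0 °C to rt
Reagents that add atoms: none
Why: Periodate (Malaprade) cleavage acts only on the 1,2-diol and releases the C7 ketone under neutral conditions that should not epimerise C6.

Step 18
Reactants: 22 hydroxy ketone
Product: 23 diol (C7 hydroxyl trans to H6 with the C7 methyl cis to H6; C4 hydroxyl cis to the C6–C7 bond)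
Conditions: MeLi, CeCl3, THF, −78 °C
Reagents that add atoms: methyllithium, [Li]C
Why: Organocerium (Imamoto) 1,2-addition: the weakly basic reagent should add without enolising towards C6, and the free C4 hydroxyl only consumes one equivalent. The methyl group is expected to enter from the convex face of the cis-fused bicycle (the side of H6), which leaves the hydroxyl on the concave face as in the target.

Step 19
Reactants: 23 diol, 24 isovanillic acid
Product: 25 (2R,4aS,9S,9aR)-9-hydroxy-3,5,5,9-tetramethyl-2,4a,5,6,7,8,9,9a-octahydro-1H-benzo[7]annulen-2-yl 3-hydroxy-4-methoxybenzoate (target)
Conditions: PPh3, DIAD, THF, 0 °C to rt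
Reagents that add atoms: none
Why: Mitsunobu esterification with SN2 inversion at C4 turns the alcohol cis to C7 into the ester trans to it. The carboxylic acid is far more acidic than the phenol and so acts as the nucleophile, a chemoselectivity known for unprotected phenolic acids; the tertiary C7 alcohol is not activated.

## Compound list

1 | (S)-carvone | O=C1C[C@@H](C(C)=C)CC=C1C | starting material
2 | (1S,5S)-cis-carveol | O[C@H]1C[C@@H](C(C)=C)CC=C1C | intermediate
3 | syn-epoxy alcohol (epoxide, C4 hydroxyl and C6 isopropenyl on one face) | O[C@H]1C[C@@H](C(C)=C)C[C@H]2O[C@]21C | intermediate
4 | TBS ether of 3 | CC(C)(C)[Si](C)(C)O[C@H]1C[C@@H](C(C)=C)C[C@H]2O[C@]21C | intermediate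
5 | hydroxy selenide (C2 phenylselanyl trans to the C3 hydroxyl) | CC(C)(C)[Si](C)(C)O[C@H]1C[C@@H](C(C)=C)C[C@H]([Se]c2ccccc2)[C@@]1(C)O | intermediate (not isolated)
6 | tertiary allylic alcohol (C1=C2; C3 hydroxyl cis to C4 silyloxy) | CC(C)(C)[Si](C)(C)O[C@H]1C[C@@H](C(C)=C)C=C[C@@]1(C)O | intermediate
7 | isobutyryl chloride | CC(C)C(Cl)=O | starting material
8 | tertiary allylic isobutyrate | CC(C)(C)[Si](C)(C)O[C@H]1C[C@@H](C(C)=C)C=C[C@@]1(C)OC(=O)C(C)C | intermediate
9 | trimethylsilyl ketene acetal of 8 | CC(C)(C)[Si](C)(C)O[C@H]1C[C@@H](C(C)=C)C=C[C@@]1(C)OC(O[Si](C)(C)C)=C(C)C | intermediate (not isolated)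
10 | rearranged trimethylsilyl ester (C1 bears C(CH3)2CO2SiMe3) | CC(C)(C)[Si](C)(C)O[C@H]1C[C@@H](C(C)=C)[C@H](C=C1C)C(C)(C)C(=O)O[Si](C)(C)C | intermediate (not isolated)
11 | neopentyl alcohol (C1 arm cis to C6 isopropenyl) | CC(C)(C)[Si](C)(C)O[C@H]1C[C@@H](C(C)=C)[C@H](C=C1C)C(C)(C)CO | intermediate
12 | neopentyl aldehyde | CC(C)(C)[Si](C)(C)O[C@H]1C[C@@H](C(C)=C)[C@H](C=C1C)C(C)(C)C=O | intermediate
13 | methyl enol ether (E drawn) | CC(C)(C)[Si](C)(C)O[C@H]1C[C@@H](C(C)=C)[C@H](C=C1C)C(C)(C)/C=C/OC | intermediate
14 | allylic alcohol enol ether | O[C@H]1C[C@@H](C(C)=C)[C@H](C=C1C)C(C)(C)/C=C/OC | intermediate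
15 | enone enol ether | O=C1C[C@@H](C(C)=C)[C@H](C=C1C)C(C)(C)/C=C/OC | intermediate
16 | enone aldehyde (key-step precursor) | O=C1C[C@@H](C(C)=C)[C@H](C=C1C)C(C)(C)CC=O | intermediate
17 | bicyclic enone with C9 hydroxyl and C7 methylene (key-step product) | O=C1C[C@@H]2[C@H](C=C1C)C(C)(C)C[C@@H](O)CC2=C | intermediate
18 | C9 O-phenyl thionocarbonate of 17 | O=C1C[C@@H]2[C@H](C=C1C)C(C)(C)C[C@@H](OC(=S)Oc3ccccc3)CC2=C | intermediate
19 | deoxygenated bicyclic enone with C7 methylene | O=C1C[C@@H]2[C@H](C=C1C)C(C)(C)CCCC2=C | intermediate
20 | enone glycol (C7 hydroxyl cis to H6; hydroxymethyl on C7) | O=C1C[C@@H]2[C@H](C=C1C)C(C)(C)CCC[C@]2(O)CO | intermediate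
21 | triol (C4 hydroxyl cis to the C6–C7 bond) | O[C@H]1C[C@@H]2[C@H](C=C1C)C(C)(C)CCC[C@]2(O)CO | intermediate
22 | hydroxy ketone (C7 ketone) | O[C@H]1C[C@@H]2[C@H](C=C1C)C(C)(C)CCCC2=O | intermediate
23 | diol (C7 hydroxyl trans to H6; C4 hydroxyl cis to C7) | O[C@H]1C[C@@H]2[C@H](C=C1C)C(C)(C)CCC[C@]2(C)O | intermediate
24 | isovanillic acid | COc1ccc(C(=O)O)cc1O | starting material
25 | target isovanillate | COc1ccc(C(=O)O[C@@H]2C[C@@H]3[C@H](C=C2C)C(C)(C)CCC[C@]3(C)O)cc1O | target

## Step count and risks

Total: 19 steps. Longest linear sequence: 19 steps, from (S)-carvone (1) to 25; 7 and 24 are used as purchased.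

**Step 12 (key step).** The Lewis acid may divert the substrate: aldol-type closure of the C5 enol onto C9, proton loss towards C6 or C8 giving an endocyclic alkene, chloride capture, or oligomerisation if the seven-membered closure is slow. The fallback sets out from 16. Ene-type chlorination of the isopropenyl group with HOCl generated from Ca(OCl)2 and CO2 (the known conversion of an isopropenyl group into a 2-(chloromethyl)vinyl group) should give the allylic chloride F1. CrCl2 in THF (Nozaki–Hiyama allylation with divalent chromium) then adds the allyl unit to the C9 aldehyde through its γ-carbon C8. This forms the same C8–C9 bond by a two-electron allylmetal addition and regenerates the exocyclic C7 methylene, rejoining the route at 17.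

**Step 6.** The lithium enolate of a hindered tertiary allylic ester may fragment to a ketene and the alkoxide before it is silylated, or enolisation may be incomplete, and the shift has to build a quaternary centre beside a branched ring carbon. The fallback sets out from 6. Acylation with 2-bromoisobutyryl bromide (n-BuLi, THF, −78 °C) gives the bromo ester F2. Zinc dust and TMSCl in THF–MeCN at reflux (Reformatsky–Claisen rearrangement) generate ketene acetal 9 without an amide base; after the shift to 10 and aqueous hydrolysis the carboxylic acid F3 is obtained, and LiAlH4 reduction returns to the route at 11.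

**Step 14.** Radical side reactions may intervene: conjugate reduction of the enone by the tin hydride, or transannular addition of the C9 radical to the enone. The fallback is ionic and sets out from 17. MsCl and Et3N give the mesylate F4, Luche reduction gives the allylic alcohol mesylate F5, LiEt3BH in THF displaces the sulfonate by hydride to give the allylic alcohol F6, and MnO2 oxidation returns to the route at 19.

**Step 18.** Facial selectivity in the methyl transfer may be poor or reversed, and the α-branched ketone may enolise or be held as a bridged hemiketal with the C4 hydroxyl. The fallback sets out from 19 and delivers oxygen instead of carbon. mCPBA epoxidises only the exocyclic alkene, giving the spiro-epoxide F7. LiAlH4 then reduces the C4 ketone (in the carvone to cis-carveol sense) and opens the epoxide at its CH2 terminus, returning to the route at 23. This sequence gives 23 only if the concave face is the accessible one, which is exactly the case in which step 18 fails on selectivity.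

**Step 19.** The free phenol may be alkylated in competition with the carboxylate, and the allylic oxyphosphonium ion may undergo SN2' attack or elimination. The fallback removes the phenol from play and sets out from 24. TBSCl and imidazole give the bis-silyl derivative F8, and AcOH in THF–H2O cleaves the silyl ester to the O-silylated acid F9. Mitsunobu coupling of F9 with 23 gives the protected ester F10, and Bu4NF buffered with AcOH returns to the route at 25.

## Further compounds

F1 | step 12 | allylic chloride (C6 bears C(=CH2)CH2Cl; C1 arm and enone as in 16) | O=C1C[C@@H](C(=C)CCl)[C@H](C=C1C)C(C)(C)CC=O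
F2 | step 6 | 2-bromoisobutyrate of 6 | CC(C)(C)[Si](C)(C)O[C@H]1C[C@@H](C(C)=C)C=C[C@@]1(C)OC(=O)C(C)(C)Br
F3 | step 6 | rearranged carboxylic acid (C1 bears C(CH3)2CO2H) | CC(C)(C)[Si](C)(C)O[C@H]1C[C@@H](C(C)=C)[C@H](C=C1C)C(C)(C)C(=O)O
F4 | step 14 | C9 mesylate of 17 | O=C1C[C@@H]2[C@H](C=C1C)C(C)(C)C[C@@H](OS(C)(=O)=O)CC2=C
F5 | step 14 | C4 allylic alcohol C9 mesylate | O[C@H]1C[C@@H]2[C@H](C=C1C)C(C)(C)C[C@@H](OS(C)(=O)=O)CC2=C
F6 | step 14 | C4 allylic alcohol with C7 methylene | O[C@H]1C[C@@H]2[C@H](C=C1C)C(C)(C)CCCC2=C
F7 | step 18 | spiro-epoxide at C7 (oxygen on the concave face) | O=C1C[C@@H]2[C@H](C=C1C)C(C)(C)CCC[C@@]23CO3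
F8 | step 19 | tert-butyldimethylsilyl 3-(tert-butyldimethylsilyloxy)-4-methoxybenzoate | COc1ccc(C(=O)O[Si](C)(C)C(C)(C)C)cc1O[Si](C)(C)C(C)(C)C
F9 | step 19 | 3-(tert-butyldimethylsilyloxy)-4-methoxybenzoic acid | COc1ccc(C(=O)O)cc1O[Si](C)(C)C(C)(C)C
F10 | step 19 | O-silylated target ester | COc1ccc(C(=O)O[C@@H]2C[C@@H]3[C@H](C=C2C)C(C)(C)CCC[C@]3(C)O)cc1O[Si](C)(C)C(C)(C)C
A1 | alternative 1 | vinyl δ-lactone (C4 silyloxy cis to the C3 alkenyl group; E alkene) | O=C1CC[C@@H](O[Si](C)(C)C(C)(C)C)[C@@](C)(/C=C/C(C)(C)CCCOCc2ccc(OC)cc2)O1
A2 | alternative 1 | ring A carboxylic acid | CC(C)(C)[Si](C)(C)O[C@@H]1C[C@@H](C(=O)O)[C@H](C=C1C)C(C)(C)CCCOCc2ccc(OC)cc2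
A3 | alternative 2 | 3,7,7-trimethylbicyclo[4.1.0]hept-3-en-5-one (cyclopropyl enone) | CC1=CC(=O)[C@@H]2[C@H](C1)C2(C)C
A4 | alternative 2 | 2-methylfuran | Cc1ccco1
A5 | alternative 2 | oxygen-bridged tricyclic enone | CC1=CC(=O)[C@@H]2[C@H](C1)C(C)(C)[C@H]3C=C[C@]2(C)O3
A6 | alternative 3 | acyclic trienone with (E,E)-1-acetoxy-2-methyl diene | C=CC(=O)CCCC(C)(C)/C=C/C(C)=C/OC(C)=O
A7 | alternative 3 | cis-fused bicyclic keto acetate | CC(=O)O[C@H]1C[C@@H]2[C@H](C=C1C)C(C)(C)CCCC2=O
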